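Cuts: first the acyl–O bonds at C6, C2/C3 and C7. Then C3–O (acetate opening of a β C2,C3-oxirane) and the C2–O/C3–O bonds of that oxirane, back to a C2=C3–C4=C5 diene. After a retro-Wharton shift to a C4 ketone, C5–O and C6–O of an α oxirane, and last C1–O of a para-quinol.
Enabling feature: in the single six-membered carbocycle the tertiary carbinol C1 (bearing C7) stands para to C4. The ring therefore maps onto a cyclohexa-2,5-dienone with C1 and C4 on a mirror plane and with C2=C3 and C5=C6 enantiotopic. The C6–O bond of the target is cis to C1–OH.
Forward order: the carbocycle is the benzene ring of 4-hydroxybenzyl alcohol and is never opened. On it arise in turn the C5,C6-oxirane (step 3), a C1,C6-dioxolane (step 5) and the C2,C3-oxirane (step 7), and each is opened again before the end.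
Stereochemistry: a chiral primary-amine salt picks the arm and C1-OH picks the face, which fixes C1 and C6 (C5 is transient). C7-OH relays this to C2 by directed epoxidation, and SN2 inversion by acetate sets C3.
Key step: step 3

Numbering and faces (kept for every ring compound, descriptors refer to this numbering): C1 = tertiary carbinol carbon bearing C7H2, C2 and C3 = acetoxy carbons, C4=C5 = alkene, C6 = benzoyloxy carbon. α is the face of C1-OH and β is the face of C7. The target has C1-OH α, C2-OAc β, C3-OAc α and C6-OBz α, i.e. (1S,2S,3R,6S).
Catalyst: the pseudo-enantiomer of the 9-amino-9-deoxy-epi amine (quinine- or quinidine-derived) is chosen to favour the C5=C6 arm as numbered. Whichever that is, nothing else in the route changes.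

Step 1
Reactants: 1 4-hydroxybenzyl alcohol; 2 tert-butyldimethylsilyl chloride
Product: 3 4-[(tert-butyldimethylsilyloxy)methyl]phenol
Conditions: TBSCl (1.05 equiv), imidazole (2.2 equiv), DMF, 0 °C
Reagents that add atoms: tert-butyldimethylsilyl chloride, CC(C)(C)[Si](C)(C)Cl
Why: Imidazole-promoted silyl ether formation with one equivalent of chlorosilane takes the more nucleophilic primary benzylic hydroxyl ahead of the phenol, and any aryl silyl ether that forms is the more labile one and falls off on mild basic work-up.

Step 2
Reactants: 3 4-[(tert-butyldimethylsilyloxy)methyl]phenol; 4 water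
Product: 5 4-hydroxy-4-[(tert-butyldimethylsilyloxy)methyl]cyclohexa-2,5-dien-1-one (achiral para-quinol)
Conditions: PhI(OAc)2 (1.1 equiv), MeCN–H2O (3:1), 0 °C
Reagents that add atoms: water, O
Why: Hypervalent-iodine oxidative dearomatisation of a para-alkylphenol, in which water attacks the substituted para carbon C1 of the iodane-activated ring, gives the para-quinol, which is achiral because C1 and C4 lie on its mirror plane.

Step 3
Reactants: 5 achiral para-quinol; 6 hydrogen peroxide
Product: 7 (1S,5R,6S)-syn-epoxy para-quinol: C4 ketone, C2=C3 alkene, α C5,C6-oxirane cis to C1-OH [(1R,5S,6S)-5-hydroxy-5-[(tert-butyldimethylsilyloxy)methyl]-7-oxabicyclo[4.1.0]hept-3-en-2-one]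
Conditions: 9-amino(9-deoxy)epiquinine or 9-amino(9-deoxy)epiquinidine (10 mol %, pseudo-enantiomer chosen for the 1S,5R,6S epoxide), TFA (20 mol %), 50% aq H2O2 (1.1 equiv), dioxane, 30 °C
Reagents that add atoms: hydrogen peroxide, OO
Why: Proposed new method: the primary amine of the catalyst condenses with the C4 ketone of 5 to a cross-conjugated iminium ion, hydrogen peroxide held by the protonated quinuclidine adds to C6, and the resulting β-hydroperoxy enamine attacks the proximal peroxide oxygen through C5 and expels water, after which hydrolysis returns the amine. The oxirane, the only ring formed, closes in a 3-exo-tet mode and can only be cis-fused to the carbocycle, so C5 follows C6. The closest known reaction types are the Weitz–Scheffer epoxidation of simple cyclic enones with aqueous hydrogen peroxide under cinchona primary-amine-salt (iminium) catalysis and the base-mediated syn-epoxidation of para-quinols, whereas neither iminium formation from a para-quinol nor the differentiation of its two arms has been shown. C6 is controlled on two levels: the face by the substrate, since C1-OH hydrogen-bonds the incoming peroxide and the bulky CH2OTBS group screens the β face, and the arm by the catalyst. Because α attack on C5=C6 and α attack on C2=C3 are mirror-image events of opposite local Re/Si sense, the enantioface preference that such catalysts show for cyclohexenone becomes arm selection here, and this choice alone makes C1 stereogenic (S). Mono-epoxidation is secured by near-stoichiometric peroxide, and the minor enantiomer keeps the arm that is matched to the catalyst, so it should be drained to the achiral bis-epoxide and the enantiomeric purity of 7 should rise with conversion.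

Step 4
Reactants: 7 syn-epoxy para-quinol; 8 hydrazine (as the hydrate)
Product: 10 (1S,6S)-1-[(tert-butyldimethylsilyloxy)methyl]cyclohexa-2,4-diene-1,6-diol, via epoxy hydrazone 9 (not isolated)
Conditions: N2H4·H2O (3 equiv), AcOH (0.2 equiv), MeOH, Ar, 0 °C to rt
Reagents that add atoms: none
Why: Wharton transposition, known also for epoxides of cross-conjugated dienones: hydrazone 9 opens the oxirane at C5 to an alkenyl diazene that loses N2 and is protonated at C4, so C4=C5 appears while the C6–O bond is never broken and C6 keeps its α oxygen, and a Payne shift is excluded because C1-OH and the oxirane are cis.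

Step 5
Reactants: 10 cis-diene diol; 11 2,2-dimethoxypropane
Product: 12 (1S,6S)-1,6-O-isopropylidene ketal of 10 (cis-fused dioxolane on the α face, C7-OTBS on the β face)
Conditions: Me2C(OMe)2, PPTS (5 mol %), CH2Cl2, 0 °C to rt; Et3N quench
Reagents that add atoms: 2,2-dimethoxypropane, COC(C)(C)OC
Why: Acid-catalysed transketalisation, routine for arene cis-dihydrodiols, can bridge only the cis C1/C6 oxygens and thereby silences C1-OH as a directing group, covers the α face and blocks dehydrative aromatisation.

Step 6
Reactants: 12 silyl ether ketal
Product: 13 (1S,6S)-1-(hydroxymethyl)cyclohexa-2,4-diene-1,6-diol 1,6-O-isopropylidene ketal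
Conditions: TBAF (1.1 equiv), THF, 0 °C
Reagents that add atoms: none
Why: Fluoride-driven Si–O cleavage leaves ketal and diene untouched and frees C7-OH, the only hydroxyl of 13 and the one that stands on the β face.

Step 7
Reactants: 13 diene alcohol; 14 tert-butyl hydroperoxide
Product: 15 (1S,2S,3S,6S)-β-2,3-epoxy alcohol: C2,C3-oxirane on the face of C7, C4=C5 alkene, C1,C6-ketal on the α face, free C7-OH
Conditions: VO(acac)2 (5 mol %), t-BuOOH (decane, 1.2 equiv), CH2Cl2, 0 °C
Reagents that add atoms: tert-butyl hydroperoxide, CC(C)(C)OO
Why: Vanadium-catalysed hydroxyl-directed epoxidation of a homoallylic alcohol: the peroxovanadate bound to C7-O reaches only the neighbouring C2=C3 bond and only from the β face on which C7 stands, a preference that the α-face ketal reinforces, so C2–O and C3–O are both set β.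

Step 8
Reactants: 15 epoxy alcohol; 16 benzoyl chloride
Product: 17 (1S,2S,3S,6S)-C7 benzoate of 15
Conditions: BzCl (1.2 equiv), Et3N, DMAP (cat.), CH2Cl2, 0 °C
Reagents that add atoms: benzoyl chloride, O=C(Cl)c1ccccc1
Why: DMAP-catalysed acylation of the single free hydroxyl proceeds under basic conditions that a vinyl oxirane and a ketal tolerate, and it touches no stereocentre.

Step 9
Reactants: 17 epoxy benzoate; 18 acetic acid
Product: 19 C3 acetate with free C2-OH: C3-OAc α, C2-OH β, C4=C5, C1,C6-ketal α, C7-OBz [(1R,2S,3R,6S); the C1 descriptor changes through CIP ranking only]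
Conditions: AcOH, NaOAc (buffer), 40 °C
Reagents that add atoms: acetic acid, CC(=O)O
Why: Buffered acidolysis of a vinyl oxirane is an SN2 opening in which acetate attacks the allylically activated C3 rather than the neopentyl-like C2 or the ketal-flanked C5, from the α face with inversion, which gives the trans pair C3-OAc (α) and C2-OH (β), and the β-face benzoate cannot reach the rear side of either oxirane carbon.

Step 10
Reactants: 19 hydroxy acetate; 20 acetic anhydride
Product: 21 (1S,2S,3R,6S)-2,3-diacetate with C1,C6-ketal and C7-OBz
Conditions: Ac2O, pyridine, DMAP (cat.), CH2Cl2, 0 °C to rt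
Reagents that add atoms: acetic anhydride, CC(=O)OC(C)=O
Why: DMAP-catalysed acetylation of the hindered C2-OH, run directly after step 9 so that a C7-to-C2 benzoyl shift gets little time, changes no stereocentre.

Step 11
Reactants: 21 diacetate ketal; 4 water
Product: 22 (1S,2S,3R,6S)-2,3-diacetoxy-1-(benzoyloxymethyl)cyclohex-4-ene-1,6-diol
Conditions: TFA, H2O, CH2Cl2, 0 °C
Reagents that add atoms: none
Why: Acid hydrolysis of the isopropylidene ketal spares the three esters at 0 °C, and ionisation at allylic C3 or C6 is held back by the electron-withdrawing acyloxy neighbours.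

Step 12
Reactants: 22 C1,C6-diol; 16 benzoyl chloride
Product: 23 (1S,2S,3R,6S)-2,3-diacetoxy-6-benzoyloxy-1-(benzoyloxymethyl)cyclohex-4-en-1-ol
Conditions: BzCl (1.2 equiv), pyridine, DMAP (cat.), CH2Cl2, 0 °C
Reagents that add atoms: benzoyl chloride, O=C(Cl)c1ccccc1
Why: Site-selective acylation takes the secondary allylic C6-OH while the tertiary C1-OH, buried between three substituted carbons, stays free, and a benzoyl shift from C7 to C6 in 22 would be harmless because benzoylation of the freed C7-OH leads to the same product.

Compound list
1 | 4-hydroxybenzyl alcohol | OCc1ccc(O)cc1 | starting material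
2 | tert-butyldimethylsilyl chloride | CC(C)(C)[Si](C)(C)Cl | starting material
3 | 4-[(tert-butyldimethylsilyloxy)methyl]phenol | CC(C)(C)[Si](C)(C)OCc1ccc(O)cc1 | intermediate
4 | water | O | starting material
5 | 4-hydroxy-4-[(tert-butyldimethylsilyloxy)methyl]cyclohexa-2,5-dien-1-one | O=C1C=CC(O)(CO[Si](C)(C)C(C)(C)C)C=C1 | intermediate
6 | hydrogen peroxide | OO | starting material
7 | (1S,5R,6S)-syn-epoxy para-quinol | O=C1C=C[C@](O)(CO[Si](C)(C)C(C)(C)C)[C@H]2O[C@@H]12 | intermediate
8 | hydrazine (used as the hydrate) | NN | starting material
9 | hydrazone of 7 (ring configuration as in 7, not isolated) | NN=C1C=C[C@](O)(CO[Si](C)(C)C(C)(C)C)[C@H]2O[C@@H]12 | intermediate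
10 | (1S,6S)-1-[(tert-butyldimethylsilyloxy)methyl]cyclohexa-2,4-diene-1,6-diol | O[C@H]1C=CC=C[C@]1(O)CO[Si](C)(C)C(C)(C)C | intermediate
11 | 2,2-dimethoxypropane | COC(C)(C)OC | starting material
12 | (1S,6S)-1,6-O-isopropylidene ketal of 10 | CC1(C)O[C@H]2C=CC=C[C@@]2(CO[Si](C)(C)C(C)(C)C)O1 | intermediate
13 | (1S,6S)-C7 alcohol (desilylated 12) | CC1(C)O[C@H]2C=CC=C[C@@]2(CO)O1 | intermediate
14 | tert-butyl hydroperoxide | CC(C)(C)OO | starting material
15 | (1S,2S,3S,6S)-β-2,3-epoxy alcohol | CC1(C)O[C@H]2C=C[C@@H]3O[C@@H]3[C@@]2(CO)O1 | intermediate
16 | benzoyl chloride | O=C(Cl)c1ccccc1 | starting material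
17 | (1S,2S,3S,6S)-β-2,3-epoxy C7 benzoate | CC1(C)O[C@H]2C=C[C@@H]3O[C@@H]3[C@@]2(COC(=O)c4ccccc4)O1 | intermediate
18 | acetic acid | CC(=O)O | starting material
19 | (1R,2S,3R,6S)-C3 acetate, C2 alcohol | CC1(C)O[C@H]2C=C[C@@H](OC(C)=O)[C@H](O)[C@@]2(COC(=O)c3ccccc3)O1 | intermediate
20 | acetic anhydride | CC(=O)OC(C)=O | starting material
21 | (1S,2S,3R,6S)-2,3-diacetate ketal | CC1(C)O[C@H]2C=C[C@@H](OC(C)=O)[C@H](OC(C)=O)[C@@]2(COC(=O)c3ccccc3)O1 | intermediate
22 | (1S,2S,3R,6S)-2,3-diacetoxy-1-(benzoyloxymethyl)cyclohex-4-ene-1,6-diol | O[C@H]1C=C[C@@H](OC(C)=O)[C@H](OC(C)=O)[C@]1(O)COC(=O)c2ccccc2 | intermediate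
23 | (1S,2S,3R,6S)-2,3-diacetoxy-6-benzoyloxy-1-(benzoyloxymethyl)cyclohex-4-en-1-ol | CC(=O)O[C@@H]1C=C[C@H](OC(=O)c2ccccc2)[C@@](O)(COC(=O)c2ccccc2)[C@H]1OC(C)=O | target

Total step count: 12. Longest linear sequence: 12 steps (1 to 23).

Steps most likely to fail

Step 3 (iminium formation and arm selection). The hindered, cross-conjugated C4 ketone may condense too slowly with the amine. Uncatalysed peroxide addition without arm selection, or a second epoxidation, could then take over. The fallback replaces catalytic desymmetrisation by racemic epoxidation and enzymatic resolution, all known reaction types. Setting out from 5, a hydroxyl-directed Weitz–Scheffer epoxidation (30% H2O2, aq NaOH, THF, 0 °C) should give the racemic syn-epoxy para-quinol F1. The Wharton conditions of step 4 should carry it, by way of the racemic epoxy hydrazone F2, to the racemic cis-diene diol F3. A lipase-catalysed kinetic resolution follows (Candida antarctica lipase B, vinyl acetate, MTBE, rt). By the empirical size rule for secondary alcohols it should acetylate C6-OH of the (1R,6R) enantiomer to the monoacetate F4 and leave the (1S,6S) diol untouched. After chromatography the route is rejoined at 10.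

Step 4 (Wharton transposition). Conjugate addition of hydrazine at C2, or its attack on the oxirane, may outrun hydrazone formation. The diene diol may also dehydrate to a phenol before it is secured as the ketal. The fallback uses hydride reduction and reductive β-elimination in place of a diazene. Setting out from 7, a Luche reduction (NaBH4, CeCl3·7H2O, MeOH, −78 °C) should give the C4 carbinol F5. Either C4 epimer serves, because C4 becomes sp2. An Appel-type iodination (PPh3, I2, imidazole, THF, 0 °C) should convert the secondary allylic hydroxyl, not the tertiary one, into the C4 iodide F6. Activated zinc (THF–aq NH4Cl, 0 °C) should then insert into C4–I and expel the C5–O bond of the oxirane in a Boord-type elimination. This creates C4=C5 and leaves the C6–O bond untouched. The route is rejoined at 10.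

Step 7 (directed epoxidation). Oxygen transfer may lose its direction and go to the less hindered C4=C5 bond. The Lewis-acidic vanadium may open the vinyl oxirane once it has formed, and a slow reaction gives the diene time for Diels–Alder dimerisation. The fallback uses cycloaddition and deoxygenation instead of metal-directed oxygen transfer. Setting out from 13, photo-oxygenation (O2, tetraphenylporphyrin, hν, CH2Cl2, −30 °C) should add singlet oxygen across C2 and C5 on the β face, away from the ketal, as is known for arene cis-diol acetonides. This should give the β C2,C5-endoperoxide F7. Triphenylphosphine (toluene, 0 °C to rt) should attack the less hindered peroxide oxygen on C5. The C2 alkoxide so released should close onto C3 in an SN2′ displacement, which moves the alkene to C4=C5 and forms the β C2,C3-oxirane. The route is rejoined at 15.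

Further compounds
F1 | step 3 | racemic syn-epoxy para-quinol (7 and its enantiomer) | O=C1C=C[C@](O)(CO[Si](C)(C)C(C)(C)C)[C@H]2O[C@@H]12.O=C1C=C[C@@](O)(CO[Si](C)(C)C(C)(C)C)[C@@H]2O[C@H]12
F2 | step 3 | racemic epoxy hydrazone (9 and its enantiomer, not isolated) | NN=C1C=C[C@](O)(CO[Si](C)(C)C(C)(C)C)[C@H]2O[C@@H]12.NN=C1C=C[C@@](O)(CO[Si](C)(C)C(C)(C)C)[C@@H]2O[C@H]12
F3 | step 3 | racemic cis-diene diol (10 and its enantiomer) | O[C@H]1C=CC=C[C@]1(O)CO[Si](C)(C)C(C)(C)C.O[C@@H]1C=CC=C[C@@]1(O)CO[Si](C)(C)C(C)(C)C
F4 | step 3 | (1R,6R)-6-acetoxy-1-[(tert-butyldimethylsilyloxy)methyl]cyclohexa-2,4-dien-1-ol | CC(=O)O[C@@H]1C=CC=C[C@@]1(O)CO[Si](C)(C)C(C)(C)C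
F5 | step 4 | C4 carbinol of 7 (C4 epimers, other centres as in 7) | OC1C=C[C@](O)(CO[Si](C)(C)C(C)(C)C)[C@H]2O[C@@H]12
F6 | step 4 | C4 iodide (C4 epimers, other centres as in 7) | IC1C=C[C@](O)(CO[Si](C)(C)C(C)(C)C)[C@H]2O[C@@H]12
F7 | step 7 | β C2,C5-endoperoxide of 13 (peroxide bridge on the face of C7, C3=C4 alkene, ketal α) | CC1(C)O[C@H]2[C@H]3C=C[C@H](OO3)[C@@]2(CO)O1
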